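**Retrosynthetic overview**

1. The target is an achiral diaryl ether. The last disconnections are pivalate removal, the ring A prenyl group (Claisen rearrangement of a 1,1-dimethylallyl aryl ether onto C3 of ring A) and the ring A methyl ester (methoxycarbonylation of an aryl bromide).
2. The strategy rests on ring B: ether oxygen on C1', CH2OH on C2' and mutually meta methoxy oxygens on C4' and C6'. This is the pattern of a 4-aryloxy-5-(oxymethyl)cyclohexane-1,3-dione.
3. Ring B is therefore cut at C1'–C2' (Michael addition) and C4'–C5' (Claisen acylation) into an aryloxyacetone and a 4-silyloxybut-2-enoate.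
4. Ring order: ring A comes ready-made from orcinol. Ring B is built on the ring A ether oxygen as a dione (step 6) and aromatized with I2/MeOH (step 7).
5. Bromine holds the place of the ring A ester through the annulation; an ortho ester would condense with the aryloxy ketone under base.

Key step: step 6

Remark on the chemistry: the HI released in the I2/MeOH aromatization is assumed to cleave the primary TBS ether in the same flask. The free benzylic alcohol is therefore taken as the product of step 7 and is protected as a pivalate before the BCl3 step. The target has no stereocenter; the two centers made in step 6 are erased in step 7.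

**Route**

Step 1
Reactants: 1 orcinol (5-methylbenzene-1,3-diol)
Product: 2 1,3-diisopropoxy-5-methylbenzene
Conditions: 2-bromopropane (excess), K2CO3, DMF, 70 °C
Reagents that add atoms: 2-bromopropane, CC(C)Br
Why: Double Williamson ether synthesis should alkylate both phenoxides, and the isopropyl groups can later be removed by a Lewis acid without touching methyl ethers.

Step 2
Reactants: 2 1,3-diisopropoxy-5-methylbenzene
Product: 4 2-bromo-1,3-diisopropoxy-5-methylbenzene, via aryllithium 3 (not isolated)
Conditions: n-BuLi, TMEDA, THF, 0 °C → rt; then BrCH2CH2Br, −78 °C → rt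
Reagents that add atoms: 1,2-dibromoethane, BrCCBr
Why: Directed ortho-metalation, in which the two alkoxy groups jointly steer n-BuLi to the carbon between them, followed by bromine transfer from 1,2-dibromoethane to aryllithium 3 with loss of ethene.

Step 3
Reactants: 4 2-bromo-1,3-diisopropoxy-5-methylbenzene
Product: 6 2-bromo-3-isopropoxy-5-methylphenol, via aryloxydichloroborane 5 (not isolated)
Conditions: BCl3 (1.0 equiv), CH2Cl2, −78 → 0 °C; then H2O
Reagents that add atoms: none
Why: Lewis acid dealkylation of an aryl isopropyl ether, where one equivalent of BCl3 and the lower basicity of the remaining ether oxygen in 5 should hold the reaction at a single cleavage.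

Step 4
Reactants: 6 2-bromo-3-isopropoxy-5-methylphenol; 7 chloroacetone
Product: 8 1-(2-bromo-3-isopropoxy-5-methylphenoxy)propan-2-one
Conditions: K2CO3, acetone, reflux
Reagents that add atoms: none
Why: Williamson alkylation (SN2) of the phenoxide by the activated primary chloride places the future diaryl ether oxygen on an sp3 carbon.

Step 5
Reactants: 9 (tert-butyldimethylsilyloxy)acetaldehyde; 10 methyl (triphenylphosphoranylidene)acetate
Product: 11 methyl (E)-4-(tert-butyldimethylsilyloxy)but-2-enoate
Conditions: CH2Cl2, rt
Reagents that add atoms: none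
Why: Wittig olefination with a stabilized ylide should give the (E)-enoate; no stereocenter is formed.

Step 6
Reactants: 8 1-(2-bromo-3-isopropoxy-5-methylphenoxy)propan-2-one; 11 methyl (E)-4-(tert-butyldimethylsilyloxy)but-2-enoate
Product: 13 racemic trans-4-(2-bromo-3-isopropoxy-5-methylphenoxy)-5-{[(tert-butyldimethylsilyl)oxy]methyl}cyclohexane-1,3-dione, via Michael adduct 12 (not isolated)
Conditions: NaOMe (1.5 equiv), MeOH/THF, 0 → 60 °C; then 1 M HCl to pH 3, 0 °C
Reagents that add atoms: none
Why: Methoxide equilibrates the enolates of 8, and the enolate at the aryloxy-bearing carbon adds to the β-carbon of enoate 11, forming the C1'–C2' bond of ring B and giving keto ester 12 after proton transfer. The methyl ketone enolate of 12 then attacks the ester carbonyl and expels methoxide, forming the C4'–C5' bond in a 6-(enolendo)-exo-trig Claisen (Dieckmann-type) closure, and deprotonation of the acidic 1,3-dione makes the sequence irreversible. The closest known reaction type is the consecutive Michael–Claisen annulation of substituted acetones with α,β-unsaturated esters to 4-substituted cyclohexane-1,3-diones. The two new stereocenters (C4 and C5 of the dione) form as a racemate and should settle to the trans diastereomer, because C4 is α to a carbonyl and epimerizes under base until both substituents are equatorial; both centers vanish on aromatization, so no control is needed. The step needs Michael addition through the aryloxy-bearing carbon and not through the methyl group: the inductive effect of the aryloxy oxygen makes the OCH2 hydrogens the more acidic ones, the equilibrating alkoxide conditions favor that enolate, and in adduct 12 only the methyl terminus can reach the ester through a six-membered transition state.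

Step 7
Reactants: 13 racemic trans-4-(2-bromo-3-isopropoxy-5-methylphenoxy)-5-{[(tert-butyldimethylsilyl)oxy]methyl}cyclohexane-1,3-dione
Product: 15 [2-(2-bromo-3-isopropoxy-5-methylphenoxy)-3,5-dimethoxyphenyl]methanol, via silyl ether 14 (not isolated)
Conditions: I2 (2 equiv), MeOH, reflux; then aq. Na2S2O3
Reagents that add atoms: methanol, CO
Why: Iodine-mediated oxidative aromatization of a cyclohexane-1,3-dione in methanol, in which acid-catalysed formation of the methyl enol ethers, α-iodination and loss of HI should give resorcinol dimethyl ether 14 with both stereocenters erased, and the HI set free methanolyses the primary silyl ether.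

Step 8
Reactants: 15 [2-(2-bromo-3-isopropoxy-5-methylphenoxy)-3,5-dimethoxyphenyl]methanol
Product: 16 2-(2-bromo-3-isopropoxy-5-methylphenoxy)-3,5-dimethoxybenzyl pivalate
Conditions: PivCl, pyridine, DMAP (cat.), CH2Cl2, 0 °C → rt
Reagents that add atoms: pivaloyl chloride, CC(C)(C)C(Cl)=O
Why: DMAP-catalysed acylation of the primary benzylic alcohol gives an ester that should withstand BCl3 and the later basic and thermal steps.

Step 9
Reactants: 16 2-(2-bromo-3-isopropoxy-5-methylphenoxy)-3,5-dimethoxybenzyl pivalate
Product: 17 methyl 2-isopropoxy-4-methyl-6-{2,4-dimethoxy-6-[(pivaloyloxy)methyl]phenoxy}benzoate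
Conditions: Pd(OAc)2 (5 mol %), Xantphos (6 mol %), CO (1 atm), Et3N, MeOH, 70–80 °C
Reagents that add atoms: carbon monoxide, [C-]#[O+]; methanol, CO
Why: Palladium-catalysed methoxycarbonylation, in which zerovalent palladium formed in situ inserts into the C–Br bond, CO insertion gives an acylpalladium bromide and methanol cleaves it to the methyl ester, with Xantphos as a ligand suited to ortho-substituted bromides at atmospheric CO pressure.

Step 10
Reactants: 17 methyl 2-isopropoxy-4-methyl-6-{2,4-dimethoxy-6-[(pivaloyloxy)methyl]phenoxy}benzoate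
Product: 19 methyl 2-hydroxy-4-methyl-6-{2,4-dimethoxy-6-[(pivaloyloxy)methyl]phenoxy}benzoate, via aryloxydichloroborane 18 (not isolated)
Conditions: BCl3 (1.5 equiv), CH2Cl2, −78 → −20 °C; then H2O
Reagents that add atoms: none
Why: Chelation-controlled Lewis acid dealkylation, in which boron binds between the ester carbonyl and the ortho isopropoxy oxygen so that only this secondary alkyl ether is cleaved while the ring B methyl ethers, the pivalate and the methyl ester should remain.

Step 11
Reactants: 19 methyl 2-hydroxy-4-methyl-6-{2,4-dimethoxy-6-[(pivaloyloxy)methyl]phenoxy}benzoate; 20 3-chloro-3-methylbut-1-yne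
Product: 21 methyl 4-methyl-2-[(2-methylbut-3-yn-2-yl)oxy]-6-{2,4-dimethoxy-6-[(pivaloyloxy)methyl]phenoxy}benzoate
Conditions: DBU, CuCl2·2H2O (cat.), MeCN, 0 °C → rt
Reagents that add atoms: none
Why: Copper-catalysed O-propargylation of a phenol with a tertiary propargylic chloride, in which the copper-activated propargyl electrophile is captured by the phenoxide at the tertiary carbon and the phenol is the only group acidic enough to react.

Step 12
Reactants: 21 methyl 4-methyl-2-[(2-methylbut-3-yn-2-yl)oxy]-6-{2,4-dimethoxy-6-[(pivaloyloxy)methyl]phenoxy}benzoate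
Product: 22 methyl 4-methyl-2-[(2-methylbut-3-en-2-yl)oxy]-6-{2,4-dimethoxy-6-[(pivaloyloxy)methyl]phenoxy}benzoate
Conditions: H2 (1 atm), Pd/CaCO3 poisoned with Pb(OAc)2 (Lindlar catalyst), quinoline, EtOAc, rt
Reagents that add atoms: none
Why: Lindlar semihydrogenation should stop the terminal alkyne at the alkene and leave the aryl ethers and esters untouched.

Step 13
Reactants: 22 methyl 4-methyl-2-[(2-methylbut-3-en-2-yl)oxy]-6-{2,4-dimethoxy-6-[(pivaloyloxy)methyl]phenoxy}benzoate
Product: 24 methyl 2-hydroxy-4-methyl-3-(3-methylbut-2-en-1-yl)-6-{2,4-dimethoxy-6-[(pivaloyloxy)methyl]phenoxy}benzoate, via dienone 23 (not isolated)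
Conditions: xylenes, 130–140 °C
Reagents that add atoms: none
Why: Aromatic Claisen rearrangement, in which the [3,3]-sigmatropic shift through a chair transition state delivers the allyl terminus to C3 of ring A (the only ortho carbon bearing hydrogen), the 1,1-dimethylallyl unit arrives inverted as a linear prenyl group and tautomerisation of dienone 23 restores the phenol.

Step 14
Reactants: 24 methyl 2-hydroxy-4-methyl-3-(3-methylbut-2-en-1-yl)-6-{2,4-dimethoxy-6-[(pivaloyloxy)methyl]phenoxy}benzoate
Product: 25 methyl 2-hydroxy-6-[2-(hydroxymethyl)-4,6-dimethoxyphenoxy]-4-methyl-3-(3-methylbut-2-en-1-yl)benzoate (target)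
Conditions: NaOMe (3 equiv), MeOH, rt → 40 °C; then AcOH
Reagents that add atoms: none
Why: Base-catalysed transesterification removes the pivalate as methyl pivalate, while the ring A methyl ester can only exchange methoxide for methoxide and so should be unchanged.

**Compound list**

1 | orcinol (5-methylbenzene-1,3-diol) | Cc1cc(O)cc(O)c1 | starting material
2 | 1,3-diisopropoxy-5-methylbenzene | Cc1cc(OC(C)C)cc(OC(C)C)c1 | intermediate
3 | (2,6-diisopropoxy-4-methylphenyl)lithium | [Li]c1c(OC(C)C)cc(C)cc1OC(C)C | intermediate
4 | 2-bromo-1,3-diisopropoxy-5-methylbenzene | Cc1cc(OC(C)C)c(Br)c(OC(C)C)c1 | intermediate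
5 | (2-bromo-3-isopropoxy-5-methylphenoxy)dichloroborane | Cc1cc(OB(Cl)Cl)c(Br)c(OC(C)C)c1 | intermediate
6 | 2-bromo-3-isopropoxy-5-methylphenol | Cc1cc(O)c(Br)c(OC(C)C)c1 | intermediate
7 | chloroacetone | CC(=O)CCl | starting material
8 | 1-(2-bromo-3-isopropoxy-5-methylphenoxy)propan-2-one | CC(=O)COc1cc(C)cc(OC(C)C)c1Br | intermediate
9 | (tert-butyldimethylsilyloxy)acetaldehyde | O=CCO[Si](C)(C)C(C)(C)C | starting material
10 | methyl (triphenylphosphoranylidene)acetate | COC(=O)C=P(c1ccccc1)(c1ccccc1)c1ccccc1 | starting material
11 | methyl (E)-4-(tert-butyldimethylsilyloxy)but-2-enoate | COC(=O)/C=C/CO[Si](C)(C)C(C)(C)C | intermediate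
12 | methyl 4-(2-bromo-3-isopropoxy-5-methylphenoxy)-3-{[(tert-butyldimethylsilyl)oxy]methyl}-5-oxohexanoate (mixture of diastereomers) | COC(=O)CC(CO[Si](C)(C)C(C)(C)C)C(Oc1cc(C)cc(OC(C)C)c1Br)C(C)=O | intermediate
13 | racemic trans-4-(2-bromo-3-isopropoxy-5-methylphenoxy)-5-{[(tert-butyldimethylsilyl)oxy]methyl}cyclohexane-1,3-dione (one enantiomer drawn) | O=C1CC(=O)[C@@H](Oc2cc(C)cc(OC(C)C)c2Br)[C@H](CO[Si](C)(C)C(C)(C)C)C1 | intermediate
14 | {[2-(2-bromo-3-isopropoxy-5-methylphenoxy)-3,5-dimethoxybenzyl]oxy}(tert-butyl)dimethylsilane | COc1cc(CO[Si](C)(C)C(C)(C)C)c(Oc2cc(C)cc(OC(C)C)c2Br)c(OC)c1 | intermediate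
15 | [2-(2-bromo-3-isopropoxy-5-methylphenoxy)-3,5-dimethoxyphenyl]methanol | COc1cc(CO)c(Oc2cc(C)cc(OC(C)C)c2Br)c(OC)c1 | intermediate
16 | 2-(2-bromo-3-isopropoxy-5-methylphenoxy)-3,5-dimethoxybenzyl pivalate | COc1cc(COC(=O)C(C)(C)C)c(Oc2cc(C)cc(OC(C)C)c2Br)c(OC)c1 | intermediate
17 | methyl 2-isopropoxy-4-methyl-6-{2,4-dimethoxy-6-[(pivaloyloxy)methyl]phenoxy}benzoate | COC(=O)c1c(Oc2c(COC(=O)C(C)(C)C)cc(OC)cc2OC)cc(C)cc1OC(C)C | intermediate
18 | methyl 2-[(dichloroboranyl)oxy]-4-methyl-6-{2,4-dimethoxy-6-[(pivaloyloxy)methyl]phenoxy}benzoate | COC(=O)c1c(Oc2c(COC(=O)C(C)(C)C)cc(OC)cc2OC)cc(C)cc1OB(Cl)Cl | intermediate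
19 | methyl 2-hydroxy-4-methyl-6-{2,4-dimethoxy-6-[(pivaloyloxy)methyl]phenoxy}benzoate | COC(=O)c1c(Oc2c(COC(=O)C(C)(C)C)cc(OC)cc2OC)cc(C)cc1O | intermediate
20 | 3-chloro-3-methylbut-1-yne | C#CC(C)(C)Cl | starting material
21 | methyl 4-methyl-2-[(2-methylbut-3-yn-2-yl)oxy]-6-{2,4-dimethoxy-6-[(pivaloyloxy)methyl]phenoxy}benzoate | COC(=O)c1c(Oc2c(COC(=O)C(C)(C)C)cc(OC)cc2OC)cc(C)cc1OC(C)(C)C#C | intermediate
22 | methyl 4-methyl-2-[(2-methylbut-3-en-2-yl)oxy]-6-{2,4-dimethoxy-6-[(pivaloyloxy)methyl]phenoxy}benzoate | COC(=O)c1c(Oc2c(COC(=O)C(C)(C)C)cc(OC)cc2OC)cc(C)cc1OC(C)(C)C=C | intermediate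
23 | methyl 4-methyl-5-(3-methylbut-2-en-1-yl)-6-oxo-2-{2,4-dimethoxy-6-[(pivaloyloxy)methyl]phenoxy}cyclohexa-1,3-diene-1-carboxylate (racemic) | COC(=O)C1=C(Oc2c(COC(=O)C(C)(C)C)cc(OC)cc2OC)C=C(C)C(CC=C(C)C)C1=O | intermediate
24 | methyl 2-hydroxy-4-methyl-3-(3-methylbut-2-en-1-yl)-6-{2,4-dimethoxy-6-[(pivaloyloxy)methyl]phenoxy}benzoate | COC(=O)c1c(Oc2c(COC(=O)C(C)(C)C)cc(OC)cc2OC)cc(C)c(CC=C(C)C)c1O | intermediate
25 | methyl 2-hydroxy-6-[2-(hydroxymethyl)-4,6-dimethoxyphenoxy]-4-methyl-3-(3-methylbut-2-en-1-yl)benzoate | COC(=O)c1c(Oc2c(CO)cc(OC)cc2OC)cc(C)c(CC=C(C)C)c1O | target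

**Step count**

Total step count: 14.
Longest linear sequence: 13 steps (steps 1–4 and 6–14; step 5 is the side branch to enoate 11).

**Three steps most likely to fail**

Step 6 (key step). What may go wrong: conjugate addition through the methyl terminus of 8, which after closure would lead to the isomeric 2-aryloxy dione. Other possible failures are base-induced γ-deprotonation and double-bond migration of enoate 11, and reversible methoxide addition to 11 outrunning C–C bond formation. Fallback: give up the annulation and attach a ready-made ring B. Phenol 6 is coupled with commercial 2-bromo-3,5-dimethoxybenzaldehyde under Ullmann conditions (CuI, picolinic acid, K3PO4, DMSO, 90 °C). The formyl-activated bromide should react in preference to the doubly flanked, electron-rich bromide of 6. The product is 2-(2-bromo-3-isopropoxy-5-methylphenoxy)-3,5-dimethoxybenzaldehyde F1, which NaBH4 in MeOH at 0 °C should reduce to alcohol 15, where the route is rejoined.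

Step 7. What may go wrong: etherification stalling at the monomethyl ether phenols, solvolysis of the freed benzylic alcohol to its methyl ether in hot methanolic HI, or electrophilic iodination of the electron-rich ring A. Fallback: separate the oxidation from the ether formation. Dione 13 is dehydrogenated with catalytic I2 in DMSO at 80 °C; DMSO reoxidizes HI, so the medium stays nearly neutral and free of methanol. This should give 4-(2-bromo-3-isopropoxy-5-methylphenoxy)-5-{[(tert-butyldimethylsilyl)oxy]methyl}benzene-1,3-diol F2. Both phenols are then methylated with MeI/K2CO3 in acetone to give silyl ether 14, now isolated, and Bu4NF in THF frees alcohol 15, where the route is rejoined.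

Step 9. What may go wrong: slow oxidative addition at the hindered, electron-rich C–Br bond flanked by two oxygens, so that protodebromination and precipitation of palladium metal outrun carbonylation. Fallback: replace the catalytic carbonylation by carboxylation of an aryllithium, setting out from alcohol 15 before pivaloylation. Treatment with n-BuLi (2.2 equiv, THF, −78 °C; alkoxide formation, then bromine–lithium exchange) and CO2 should give 2-[2-(hydroxymethyl)-4,6-dimethoxyphenoxy]-6-isopropoxy-4-methylbenzoic acid F3. Me3SiCHN2 in MeOH/toluene esterifies the acid to methyl 2-[2-(hydroxymethyl)-4,6-dimethoxyphenoxy]-6-isopropoxy-4-methylbenzoate F4, and PivCl/pyridine converts this into 17, where the route is rejoined.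

**Further compounds**

F1 | step 6 | 2-(2-bromo-3-isopropoxy-5-methylphenoxy)-3,5-dimethoxybenzaldehyde | COc1cc(C=O)c(Oc2cc(C)cc(OC(C)C)c2Br)c(OC)c1
F2 | step 7 | 4-(2-bromo-3-isopropoxy-5-methylphenoxy)-5-{[(tert-butyldimethylsilyl)oxy]methyl}benzene-1,3-diol | Oc1cc(O)c(Oc2cc(C)cc(OC(C)C)c2Br)c(CO[Si](C)(C)C(C)(C)C)c1
F3 | step 9 | 2-[2-(hydroxymethyl)-4,6-dimethoxyphenoxy]-6-isopropoxy-4-methylbenzoic acid | OC(=O)c1c(Oc2c(CO)cc(OC)cc2OC)cc(C)cc1OC(C)C
F4 | step 9 | methyl 2-[2-(hydroxymethyl)-4,6-dimethoxyphenoxy]-6-isopropoxy-4-methylbenzoate | COC(=O)c1c(Oc2c(CO)cc(OC)cc2OC)cc(C)cc1OC(C)C
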